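**Retrosynthetic overview**
1. Both aryl C-prenyl bonds (C8 and C3′) are disconnected as photochemical O→C [1,3] prenyl shifts (photo-Claisen type) from the 7-O- and 4′-O-prenyl ethers.
2. The two chromophores are orthogonal. The 7-alkoxy-5-hydroxychromanone absorbs above 320 nm and the isolated 4′-alkoxyphenyl ring absorbs only below 290 nm, so the A-ring shift is run first and the B-ring shift second.
3. The bis-prenyl ether comes from Williamson O-prenylation of the two most acidic phenols (7-OH, 4′-OH) of (2R,3R)-aromadendrin.
4. No ring is formed. The trans-(2R,3R) dihydroflavonol core and both stereocenters come from natural (+)-aromadendrin and are never touched.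

Assumption: (+)-aromadendrin, the (2R,3R)-dihydrokaempferol isolated from conifer heartwood, is taken as a purchasable chiral starting material.

**Step 1**
Reactants: 1 (2R,3R)-(+)-aromadendrin; 2 prenyl bromide (2.3 equiv)
Product: 3 (2R,3R)-7,4′-di-O-prenylaromadendrin
Conditions: K2CO3 (2.5 equiv), acetone, 40 °C, N2, 10 h
Reagents that add atoms: prenyl bromide, CC(C)=CCBr
Why: Williamson etherification takes place at the most acidic phenols, 7-OH (vinylogous acid) and 4′-OH. The 5-OH is chelated to C4=O and the 3-OH is a hindered secondary alcohol, so both stay free. The mild base at 40 °C avoids retro-oxa-Michael ring opening, so C2 and C3 keep their trans configuration and no new stereocenter forms.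

**Step 2**
Reactants: 3
Product: 4 (2R,3R)-8-prenyl-4′-O-prenylaromadendrin
Conditions: hν (Rayonet 350 nm lamps, Pyrex, λ > 320 nm), MeCN, degassed (Ar), 10 °C, 3 h
Reagents that add atoms: none
Why: Proposed new method: excitation of the 7-alkoxy-5-hydroxychromanone charge-transfer band weakens the ArO–CH2 bond (about 50 kcal/mol), and cleavage gives a caged phenoxyl/prenyl radical pair. The pair recombines at an ortho carbon through the unhindered primary prenyl terminus, and the resulting dienone tautomerizes to the 7-OH phenol. The para position (C4a) is blocked, and C8 should be favoured over C6 by the higher C7–C8 bond order. The 4′-O-prenyl ether is transparent above 320 nm and survives. The closest known reactions are the photo-Claisen rearrangement of allyl aryl ethers and of 7-allyloxycoumarins. The sp3 centers C2 and C3 are remote from the reacting bonds, so no stereocenter is set or changed.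

**Step 3**
Reactants: 4
Product: 5 Lespedezaflavanone C ((2R,3R)-8,3′-diprenylaromadendrin)
Conditions: hν (254 nm low-pressure Hg lamps, quartz), MeCN, degassed (Ar), 10 °C, 6 h
Reagents that add atoms: none
Why: Proposed new method: this is the same O→C photo-Claisen manifold applied to the 4′-O-prenyl ether. Short-wavelength excitation of the isolated alkyl-aryl ether ring gives a radical pair, and recombination at the ortho carbon C3′ (para is blocked by C2) followed by tautomerization gives the 3′-prenyl-4′-OH phenol. The 5-OH/C4=O chelate channels A-ring excitation into ESIPT, so the chromanone is comparatively photostable. Stereochemistry is carried through unchanged from 1.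

**Compound list**
1 | (2R,3R)-(+)-aromadendrin | Oc1ccc(cc1)[C@H]2Oc3cc(O)cc(O)c3C(=O)[C@@H]2O | starting material
2 | prenyl bromide (1-bromo-3-methylbut-2-ene) | CC(C)=CCBr | starting material
3 | (2R,3R)-7,4′-di-O-prenylaromadendrin | CC(C)=CCOc1ccc(cc1)[C@H]2Oc3cc(OCC=C(C)C)cc(O)c3C(=O)[C@@H]2O | intermediate
4 | (2R,3R)-8-prenyl-4′-O-prenylaromadendrin | CC(C)=CCOc1ccc(cc1)[C@H]2Oc3c(CC=C(C)C)c(O)cc(O)c3C(=O)[C@@H]2O | intermediate
5 | Lespedezaflavanone C | CC(C)=CCc1cc([C@H]2Oc3c(CC=C(C)C)c(O)cc(O)c3C(=O)[C@@H]2O)ccc1O | target

**Totals:** 3 steps; longest linear sequence 3 steps from 1.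

**Three steps most likely to fail**
1. **Step 2 (proposed new A-ring photo-shift).** Risks are C6/C8 mixtures, reverse-prenyl isomers, and de-prenylation by escape of the radical pair.
   - Fallback (known chemistry): build the 7-O-(1,1-dimethylallyl) ether by CuI/DBU coupling with 3-chloro-3-methylbut-1-yne followed by Lindlar hydrogenation, then run the thermal [3,3] Claisen rearrangement (Eu(fod)3, 80 °C). This delivers the normal 8-prenyl group, and the minor C6 isomer is removed by HPLC.
2. **Step 3 (B-ring photo-shift at 254 nm).** Risks are competing benzylic C2–O1 photocleavage and inner-filter loss to the A ring.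
   - Fallback (known chemistry): cap 7-OH as its prenyl ether with 1 equiv of 2, convert 4′-OH to the 1,1-dimethylallyl ether (propargylation, Lindlar), and run the thermal Claisen at 4′ to give the 3′-prenyl phenol. Then do the A-ring shift by the Step 2 route or its fallback.
3. **Step 1 (selective bis-O-prenylation).** Risks are C2 epimerization or ring opening, over-alkylation at 5-OH or 3-OH, and C-alkylation.
   - Fallback (known chemistry): use base-free Tsuji–Trost O-prenylation with prenyl methyl carbonate and Pd(PPh3)4 in THF at 25 °C, which removes base-mediated epimerization.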